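**Retrosynthetic overview**

1. The target is reached by one acidolysis of a bis-tert-butyl-protected diester, itself cut at the ester bond into a primary alcohol on the dihydrobenzofuran side chain and O-tert-butyl-p-coumaric acid; ring A (benzo ring) and ring C (phenol ring of the ester) are bought as 4-oxygenated benzaldehydes and olefinated to (E)-acrylates.
2. Ring B (the dihydrofuran, the only ring built) is closed through the C3–C3a bond by palladium-catalysed intramolecular C(sp3)–H arylation of an acyclic ortho-bromoaryl sec-alkyl ether, so C3 enters as a plain methyl group and never needs a functional handle.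
3. Enabling feature: C3 is a CH2 lying β to the ring oxygen O1 and bonded to C3a, the arene carbon ortho to O1; in the open ether this methyl group is the only primary C–H that palladium at C3a can reach through a six-membered palladacycle (Pd, C3a, C7a, O1, C2, C3), while C2 and C1' carry only methine hydrogens.
4. The ether comes from a Mitsunobu inversion (O1–C2 bond) of a 2-bromophenol cinnamate with an anti-configured 3-hydroxy-2-methylbutyl silyl ether, made from methyl (R)-3-hydroxybutanoate by Fráter–Seebach methylation (sets C1'), reduction and silylation; C2 comes from the chiral pool and is inverted once.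
5. Ring order: rings A and C are preformed, ring B is formed in step 6, followed by desilylation, esterification and global deprotection.

Key step: step 6

Remark: locants O1, C2, C3, C3a and C7a refer to the 2,3-dihydro-1-benzofuran and C1' to the side-chain stereocentre; both stereocentres are read as S from the SMILES, and the aryl sec-alkyl ether is assumed to behave in the C–H arylation like the tert-alkyl ethers and N-sec-alkyl anilides of the precedent.

**Route**

Step 1
Reactants: 1 methyl (R)-3-hydroxybutanoate
Product: 3 methyl (2R,3R)-3-hydroxy-2-methylbutanoate, via dilithium alkoxide enolate 2 (not isolated)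
Conditions: LiN(iPr)2 (2.2 equiv), THF, −78 to −20 °C; then MeI, DMPU, −78 to 0 °C; AcOH quench
Reagents that add atoms: methyl iodide, CI
Why: Fráter–Seebach alkylation, in which the chelated dilithium alkoxide–enolate is methylated on the face anti to the C3 methyl group, so that the existing carbinol centre should set the new methyl-bearing centre (the later C1') with high anti selectivity.

Step 2
Reactants: 3 methyl (2R,3R)-3-hydroxy-2-methylbutanoate
Product: 4 (2S,3R)-2-methylbutane-1,3-diol
Conditions: LiAlH4, THF, 0 °C to rt; H2O work-up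
Reagents that add atoms: none
Why: Hydride reduction of the ester to the primary alcohol should leave both stereocentres untouched, since neither is epimerised under these conditions (the descriptor at the methyl-bearing carbon changes only because the priorities change).

Step 3
Reactants: 4 (2S,3R)-2-methylbutane-1,3-diol
Product: 5 (2R,3S)-4-[(tert-butyldiphenylsilyl)oxy]-3-methylbutan-2-ol
Conditions: TBDPSCl (1.05 equiv), imidazole, CH2Cl2, 0 °C
Reagents that add atoms: tert-butyl(chloro)diphenylsilane, CC(C)(C)[Si](Cl)(c1ccccc1)c1ccccc1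
Why: Chemoselective silylation, in which the bulky silyl chloride should react at the unhindered primary hydroxyl and leave the α-branched secondary hydroxyl free for the etherification.

Step 4
Reactants: 6 3-bromo-4-hydroxybenzaldehyde
Product: 7 tert-butyl (E)-3-(3-bromo-4-hydroxyphenyl)prop-2-enoate
Conditions: Ph3P=CHCO2tBu (1.3 equiv), toluene, 80 °C
Reagents that add atoms: tert-butyl (triphenylphosphoranylidene)acetate, CC(C)(C)OC(=O)C=P(c1ccccc1)(c1ccccc1)c1ccccc1
Why: Wittig olefination with a stabilised ylide should give the (E)-cinnamate selectively and tolerates the free phenol, while the tert-butyl ester is chosen to survive steps 5 to 9 and to fall in the final acidolysis.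

Step 5
Reactants: 5 (2R,3S)-4-[(tert-butyldiphenylsilyl)oxy]-3-methylbutan-2-ol; 7 tert-butyl (E)-3-(3-bromo-4-hydroxyphenyl)prop-2-enoate
Product: 8 tert-butyl (E)-3-[3-bromo-4-({(2S,3S)-4-[(tert-butyldiphenylsilyl)oxy]-3-methylbutan-2-yl}oxy)phenyl]prop-2-enoate
Conditions: PPh3, DIAD, toluene, 0 °C to rt
Reagents that add atoms: none
Why: Mitsunobu etherification, in which the acidic ortho-bromophenol displaces the oxyphosphonium ion of 5 by an SN2 process, so that the carbinol centre is inverted from R to S and becomes the future C2 while the neighbouring methyl-bearing centre is untouched.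

Step 6
Reactants: 8 tert-butyl (E)-3-[3-bromo-4-({(2S,3S)-4-[(tert-butyldiphenylsilyl)oxy]-3-methylbutan-2-yl}oxy)phenyl]prop-2-enoate
Product: 9 tert-butyl (E)-3-[(2S)-2-{(2S)-1-[(tert-butyldiphenylsilyl)oxy]propan-2-yl}-2,3-dihydro-1-benzofuran-5-yl]prop-2-enoate
Conditions: Pd(OAc)2 (5 mol %), PCy3·HBF4 (10 mol %), PivOH (30 mol %), Cs2CO3 (1.5 equiv), mesitylene (0.05 M), 135 °C
Reagents that add atoms: none
Why: Oxidative addition of the C–Br bond to zerovalent palladium (formed from Pd(OAc)2 and PCy3) gives an arylpalladium bromide at C3a, bromide is exchanged for pivalate, the terminal methyl group is cleaved by carboxylate-assisted concerted metalation–deprotonation, and C(sp3)–C(sp2) reductive elimination forms the C3–C3a bond and returns zerovalent palladium. The closest known reaction type is the palladium-catalysed intramolecular methyl C–H arylation of 2-halophenyl alkyl ethers to 2,3-dihydrobenzofurans and of N-alkyl-2-haloanilides to indolines, the latter also with a hydrogen-bearing carbon next to the heteroatom as here. Ring B is closed in a five-membered (formally 5-exo) mode by reductive elimination from the six-membered palladacycle Pd–C3a–C7a–O1–C2–C3. No stereocentre is created, and C2 and C1' are carried through unchanged because no bond at these centres is broken. The step needs site selectivity for this methyl group over the C1' methyl and the CH2OSi methylene (both would require a seven-membered palladacycle) and over the methine C–H bonds (concerted metalation–deprotonation strongly prefers primary C–H bonds), and chemoselectivity over Heck-type reactions of the β-substituted acrylate, which the intramolecular course, the high dilution and the sluggish insertion of 1,2-disubstituted cinnamates should secure. β-Hydride elimination from the palladacycle should be disfavoured because the C2–H bond cannot become syn-coplanar with the Pd–C3 bond inside the six-membered ring.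

Step 7
Reactants: 9 tert-butyl (E)-3-[(2S)-2-{(2S)-1-[(tert-butyldiphenylsilyl)oxy]propan-2-yl}-2,3-dihydro-1-benzofuran-5-yl]prop-2-enoate
Product: 10 tert-butyl (E)-3-[(2S)-2-[(2S)-1-hydroxypropan-2-yl]-2,3-dihydro-1-benzofuran-5-yl]prop-2-enoate
Conditions: Bu4NF, AcOH (1:1), THF, 0 °C to rt
Reagents that add atoms: none
Why: Fluoride-mediated desilylation buffered with acetic acid should free the primary alcohol without base-induced damage to the acrylate ester or to the stereocentres.

Step 8
Reactants: 11 4-tert-butoxybenzaldehyde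
Product: 13 (E)-3-(4-tert-butoxyphenyl)prop-2-enoic acid, via arylidenemalonic acid 12 (not isolated)
Conditions: malonic acid (2 equiv), piperidine (cat.), pyridine, 90 °C
Reagents that add atoms: malonic acid, OC(=O)CC(=O)O
Why: Knoevenagel–Doebner condensation, in which the arylidenemalonic acid decarboxylates in hot pyridine to the (E)-cinnamic acid while the basic medium spares the acid-labile aryl tert-butyl ether.

Step 9
Reactants: 10 tert-butyl (E)-3-[(2S)-2-[(2S)-1-hydroxypropan-2-yl]-2,3-dihydro-1-benzofuran-5-yl]prop-2-enoate; 13 (E)-3-(4-tert-butoxyphenyl)prop-2-enoic acid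
Product: 14 tert-butyl (E)-3-[(2S)-2-[(2S)-1-{[(E)-3-(4-tert-butoxyphenyl)prop-2-enoyl]oxy}propan-2-yl]-2,3-dihydro-1-benzofuran-5-yl]prop-2-enoate
Conditions: DCC, DMAP (cat.), CH2Cl2, 0 °C to rt
Reagents that add atoms: none
Why: Steglich esterification (carbodiimide activation with DMAP acyl transfer) should acylate the unhindered primary alcohol under neutral conditions that leave both tert-butyl groups, both (E)-alkenes and the stereocentres intact.

Step 10
Reactants: 14 tert-butyl (E)-3-[(2S)-2-[(2S)-1-{[(E)-3-(4-tert-butoxyphenyl)prop-2-enoyl]oxy}propan-2-yl]-2,3-dihydro-1-benzofuran-5-yl]prop-2-enoate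
Product: 15 (E)-3-[(2S)-2-[(2S)-1-{[(E)-3-(4-hydroxyphenyl)prop-2-enoyl]oxy}propan-2-yl]-2,3-dihydro-1-benzofuran-5-yl]prop-2-enoic acid
Conditions: CF3CO2H/CH2Cl2 (1:3), 0 °C to rt
Reagents that add atoms: none
Why: Acidolysis with trifluoroacetic acid should cleave the tert-butyl ester and the aryl tert-butyl ether together by loss of the tert-butyl cation as 2-methylpropene, whereas the primary alkyl cinnamate ester and the dihydrobenzofuran ether are stable to these conditions.

**Compound list**

1 | methyl (R)-3-hydroxybutanoate | C[C@@H](O)CC(=O)OC | starting material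
2 | chelated dilithium alkoxide–enolate of 1 | [Li+].[Li+].C[C@@H]([O-])/C=C(\[O-])OC | intermediate
3 | methyl (2R,3R)-3-hydroxy-2-methylbutanoate | C[C@@H](O)[C@@H](C)C(=O)OC | intermediate
4 | (2S,3R)-2-methylbutane-1,3-diol | C[C@@H](O)[C@@H](C)CO | intermediate
5 | (2R,3S)-4-[(tert-butyldiphenylsilyl)oxy]-3-methylbutan-2-ol | C[C@@H](O)[C@@H](C)CO[Si](c1ccccc1)(c1ccccc1)C(C)(C)C | intermediate
6 | 3-bromo-4-hydroxybenzaldehyde | O=Cc1ccc(O)c(Br)c1 | starting material
7 | tert-butyl (E)-3-(3-bromo-4-hydroxyphenyl)prop-2-enoate | CC(C)(C)OC(=O)/C=C/c1ccc(O)c(Br)c1 | intermediate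
8 | tert-butyl (E)-3-[3-bromo-4-({(2S,3S)-4-[(tert-butyldiphenylsilyl)oxy]-3-methylbutan-2-yl}oxy)phenyl]prop-2-enoate | C[C@H](Oc1ccc(/C=C/C(=O)OC(C)(C)C)cc1Br)[C@@H](C)CO[Si](c1ccccc1)(c1ccccc1)C(C)(C)C | intermediate
9 | tert-butyl (E)-3-[(2S)-2-{(2S)-1-[(tert-butyldiphenylsilyl)oxy]propan-2-yl}-2,3-dihydro-1-benzofuran-5-yl]prop-2-enoate | C[C@@H](CO[Si](c1ccccc1)(c1ccccc1)C(C)(C)C)[C@@H]1Cc2cc(/C=C/C(=O)OC(C)(C)C)ccc2O1 | intermediate
10 | tert-butyl (E)-3-[(2S)-2-[(2S)-1-hydroxypropan-2-yl]-2,3-dihydro-1-benzofuran-5-yl]prop-2-enoate | C[C@@H](CO)[C@@H]1Cc2cc(/C=C/C(=O)OC(C)(C)C)ccc2O1 | intermediate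
11 | 4-tert-butoxybenzaldehyde | CC(C)(C)Oc1ccc(C=O)cc1 | starting material
12 | 2-(4-tert-butoxybenzylidene)propanedioic acid | CC(C)(C)Oc1ccc(C=C(C(=O)O)C(=O)O)cc1 | intermediate
13 | (E)-3-(4-tert-butoxyphenyl)prop-2-enoic acid | CC(C)(C)Oc1ccc(/C=C/C(=O)O)cc1 | intermediate
14 | tert-butyl (E)-3-[(2S)-2-[(2S)-1-{[(E)-3-(4-tert-butoxyphenyl)prop-2-enoyl]oxy}propan-2-yl]-2,3-dihydro-1-benzofuran-5-yl]prop-2-enoate | C[C@@H](COC(=O)/C=C/c1ccc(OC(C)(C)C)cc1)[C@@H]1Cc2cc(/C=C/C(=O)OC(C)(C)C)ccc2O1 | intermediate
15 | (E)-3-[(2S)-2-[(2S)-1-{[(E)-3-(4-hydroxyphenyl)prop-2-enoyl]oxy}propan-2-yl]-2,3-dihydro-1-benzofuran-5-yl]prop-2-enoic acid | C[C@@H](COC(=O)/C=C/c1ccc(O)cc1)[C@@H]1Cc2cc(/C=C/C(=O)O)ccc2O1 | target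

**Step count and risks**

Total step count: 10 (steps 4 and 8 prepare the two arene fragments).
Longest linear sequence: 8 steps (steps 1, 2, 3, 5, 6, 7, 9, 10).

Steps most likely to fail:

Step 6. After oxidative addition the arylpalladium species may be diverted faster than the methyl C–H bond is cleaved. The diverting processes are protodebromination, 1,4-palladium migration to the ether methine followed by β-hydride elimination (loss of the side chain as an enol ether), and intermolecular Heck-type oligomerisation through the cinnamate. The fallback sets out from 7 and comes back at 9; it makes the C3–C3a bond by cross-coupling and closes ring B through the C2–O1 bond instead. α-Selective Suzuki–Miyaura prenylation of 7 with 3-methylbut-2-en-1-ylboronic acid pinacol ester (Pd(OAc)2, bulky biaryl dialkylphosphine, K3PO4) should give tert-butyl (E)-3-[4-hydroxy-3-(3-methylbut-2-en-1-yl)phenyl]prop-2-enoate F1. Allylic oxidation of the (E)-methyl group (SeO2 cat., tBuOOH) should give tert-butyl (E)-3-{4-hydroxy-3-[(E)-4-hydroxy-3-methylbut-2-en-1-yl]phenyl}prop-2-enoate F2. Silylation of the primary alcohol (TBDPSCl, imidazole; any aryl silyl ether is cleaved again with K2CO3 in MeOH) should give tert-butyl (E)-3-{3-[(E)-4-[(tert-butyldiphenylsilyl)oxy]-3-methylbut-2-en-1-yl]-4-hydroxyphenyl}prop-2-enoate F3. Asymmetric hydroboration with the appropriate enantiomer of monoisopinocampheylborane, followed by oxidation with NaBO3·4H2O, adds H and OH syn across the (E)-alkene and should give the anti-configured tert-butyl (E)-3-{3-[(2R,3S)-4-[(tert-butyldiphenylsilyl)oxy]-2-hydroxy-3-methylbutyl]-4-hydroxyphenyl}prop-2-enoate F4. Mitsunobu cyclodehydration (PPh3, DIAD) then closes ring B with inversion at C2 to give 9.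

Step 5. The oxyphosphonium ion of the α-branched secondary alcohol may eliminate to an alkene or react sluggishly with the weakly nucleophilic phenol, so that conversion is low or the configuration is partly retained. The fallback sets out from 5 and comes back at 8; it forms the aryl–oxygen bond by nucleophilic aromatic substitution at the arene, which retains the carbinol configuration, after the carbinol has been inverted with a better pronucleophile. Mitsunobu reaction of 5 with 4-nitrobenzoic acid (PPh3, DIAD) should give (2S,3S)-4-[(tert-butyldiphenylsilyl)oxy]-3-methylbutan-2-yl 4-nitrobenzoate F5. Methanolysis (K2CO3, MeOH) should give (2S,3S)-4-[(tert-butyldiphenylsilyl)oxy]-3-methylbutan-2-ol F6. Its potassium alkoxide (KN(SiMe3)2, THF, low temperature) should displace fluoride from 3-bromo-4-fluorobenzaldehyde to give 3-bromo-4-({(2S,3S)-4-[(tert-butyldiphenylsilyl)oxy]-3-methylbutan-2-yl}oxy)benzaldehyde F7. Wittig olefination with Ph3P=CHCO2tBu as in step 4 then gives 8.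

Step 10. The tert-butyl cations released may C-alkylate the liberated electron-rich phenol ring C before they are lost as 2-methylpropene. The fallback sets out from 10 and comes back at 15; it protects the phenol orthogonally as an acetate so that only one tert-butyl group is cleaved, and that while ring C is still deactivated. Steglich esterification of 10 with commercial (E)-4-acetoxycinnamic acid (DCC, DMAP) should give tert-butyl (E)-3-[(2S)-2-[(2S)-1-{[(E)-3-(4-acetoxyphenyl)prop-2-enoyl]oxy}propan-2-yl]-2,3-dihydro-1-benzofuran-5-yl]prop-2-enoate F8. Acidolysis (CF3CO2H, CH2Cl2) should give (E)-3-[(2S)-2-[(2S)-1-{[(E)-3-(4-acetoxyphenyl)prop-2-enoyl]oxy}propan-2-yl]-2,3-dihydro-1-benzofuran-5-yl]prop-2-enoic acid F9. Aminolysis of the aryl acetate with pyrrolidine, which attacks aryl esters much faster than the alkyl cinnamate, should give 15.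

Further compounds
F1 | step 6 | tert-butyl (E)-3-[4-hydroxy-3-(3-methylbut-2-en-1-yl)phenyl]prop-2-enoate | CC(C)=CCc1cc(/C=C/C(=O)OC(C)(C)C)ccc1O
F2 | step 6 | tert-butyl (E)-3-{4-hydroxy-3-[(E)-4-hydroxy-3-methylbut-2-en-1-yl]phenyl}prop-2-enoate | C/C(CO)=C\Cc1cc(/C=C/C(=O)OC(C)(C)C)ccc1O
F3 | step 6 | tert-butyl (E)-3-{3-[(E)-4-[(tert-butyldiphenylsilyl)oxy]-3-methylbut-2-en-1-yl]-4-hydroxyphenyl}prop-2-enoate | C/C(CO[Si](c1ccccc1)(c1ccccc1)C(C)(C)C)=C\Cc1cc(/C=C/C(=O)OC(C)(C)C)ccc1O
F4 | step 6 | tert-butyl (E)-3-{3-[(2R,3S)-4-[(tert-butyldiphenylsilyl)oxy]-2-hydroxy-3-methylbutyl]-4-hydroxyphenyl}prop-2-enoate | C[C@@H](CO[Si](c1ccccc1)(c1ccccc1)C(C)(C)C)[C@H](O)Cc1cc(/C=C/C(=O)OC(C)(C)C)ccc1O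
F5 | step 5 | (2S,3S)-4-[(tert-butyldiphenylsilyl)oxy]-3-methylbutan-2-yl 4-nitrobenzoate | C[C@H](OC(=O)c1ccc(cc1)[N+](=O)[O-])[C@@H](C)CO[Si](c1ccccc1)(c1ccccc1)C(C)(C)C
F6 | step 5 | (2S,3S)-4-[(tert-butyldiphenylsilyl)oxy]-3-methylbutan-2-ol | C[C@H](O)[C@@H](C)CO[Si](c1ccccc1)(c1ccccc1)C(C)(C)C
F7 | step 5 | 3-bromo-4-({(2S,3S)-4-[(tert-butyldiphenylsilyl)oxy]-3-methylbutan-2-yl}oxy)benzaldehyde | C[C@H](Oc1ccc(C=O)cc1Br)[C@@H](C)CO[Si](c1ccccc1)(c1ccccc1)C(C)(C)C
F8 | step 10 | tert-butyl (E)-3-[(2S)-2-[(2S)-1-{[(E)-3-(4-acetoxyphenyl)prop-2-enoyl]oxy}propan-2-yl]-2,3-dihydro-1-benzofuran-5-yl]prop-2-enoate | C[C@@H](COC(=O)/C=C/c1ccc(OC(C)=O)cc1)[C@@H]1Cc2cc(/C=C/C(=O)OC(C)(C)C)ccc2O1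
F9 | step 10 | (E)-3-[(2S)-2-[(2S)-1-{[(E)-3-(4-acetoxyphenyl)prop-2-enoyl]oxy}propan-2-yl]-2,3-dihydro-1-benzofuran-5-yl]prop-2-enoic acid | C[C@@H](COC(=O)/C=C/c1ccc(OC(C)=O)cc1)[C@@H]1Cc2cc(/C=C/C(=O)O)ccc2O1
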